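**Retrosynthetic overview**
1. Feature: the benzene ring (ring A) holds the pyran ring (ring B) through two neighbouring bonds, C8a–O1 and C4a–C4. These lie between the para-related oxygens on C8 and C5. Cutting both bonds leaves 3,6-dimethoxybenzyne, whose two reactive carbons are equivalent, so the annulation raises no regiochemical question.
2. Late disconnections: 5,8-hydroquinone ⇒ dimethyl ether (cerium oxidation, then dithionite); C6 cinnamoyl ⇒ C6–Br + cinnamaldehyde; (E)-allylic tertiary carbinol ⇒ side-chain epoxide (selenide opening, selenoxide elimination); C3=C4 ⇒ C4 ketone.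
3. Key disconnection: chroman-4-one ⇒ aryne + O-silylated (S)-β-hydroxy ester. Alkoxide addition makes C8a–O1, and the resulting aryl anion attacks the ester to make C4a–C4.
4. C2 is set by Sharpless epoxidation of geraniol and hydride opening, and its C–O bond is never broken afterwards. The aryne precursor comes from 2,5-dimethoxyphenol by carbamate-directed silylation.
5. Ring order: ring A is bought, ring B closes in step 9, and the phenyl ring arrives with cinnamaldehyde. After step 9 the order (epoxidise, brominate, reduce, dehydrate, open, eliminate) lets each electrophile meet only one reactive site.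

Key step: step 9

Assumption: the centres formed at the side-chain epoxide/selenide carbon, at C4 of the chromanol and at the carbinol next to C6 arise without control, are drawn undefined and are all erased later, so only C2 has to be carried; all 2H-chromenes are kept from light and prolonged heating, since reversible electrocyclic opening of ring B would scramble C2.

**Route**

Step 1
Reactants: 1 geraniol
Product: 2 (2S,3S)-2,3-epoxygeraniol
Conditions: Ti(OiPr)4 (cat.), L-(+)-diethyl tartrate (cat.), t-BuOOH, 4 Å molecular sieves, CH2Cl2, −20 °C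
Reagents that add atoms: tert-butyl hydroperoxide, CC(C)(C)OO
Why: Katsuki–Sharpless asymmetric epoxidation: the allylic hydroxyl ties the substrate to the titanium tartrate complex, so only the 2,3-alkene reacts and the L-(+)-tartrate directs oxygen to the face that gives the (2S,3S)-epoxide, whose C3 becomes C2 of the chromene.

Step 2
Reactants: 2 (2S,3S)-2,3-epoxygeraniol
Product: 3 (S)-3,7-dimethyloct-6-ene-1,3-diol
Conditions: NaAlH2(OCH2CH2OMe)2, THF, 0 °C → rt; aq. potassium sodium tartrate
Reagents that add atoms: none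
Why: Hydroxyl-directed reductive opening of a 2,3-epoxy alcohol: the alkoxyaluminate formed at the primary hydroxyl delivers hydride to C2 from within, so the 1,3-diol forms and the C3–O bond with its (S) configuration is untouched.

Step 3
Reactants: 3 (S)-3,7-dimethyloct-6-ene-1,3-diol
Product: 4 (S)-3-hydroxy-3,7-dimethyloct-6-enoic acid
Conditions: TEMPO (cat.), PhI(OAc)2, MeCN/H2O, rt
Reagents that add atoms: water, O
Why: Oxoammonium (TEMPO) oxidation: only the primary alcohol can be oxidised, water hydrates the aldehyde for the second oxidation to the acid, and neither the tertiary carbinol nor the trisubstituted alkene reacts.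

Step 4
Reactants: 4 (S)-3-hydroxy-3,7-dimethyloct-6-enoic acid
Product: 5 ethyl (S)-3-hydroxy-3,7-dimethyloct-6-enoate
Conditions: EtI, K2CO3, DMF, rt
Reagents that add atoms: ethyl iodide, CCI
Why: SN2 O-alkylation of the carboxylate under mildly basic conditions, chosen over acid-catalysed esterification so that the tertiary β-carbinol is neither dehydrated nor ionised.

Step 5
Reactants: 5 ethyl (S)-3-hydroxy-3,7-dimethyloct-6-enoate
Product: 6 ethyl (S)-3,7-dimethyl-3-(trimethylsilyloxy)oct-6-enoate
Conditions: Me3SiCl, imidazole, CH2Cl2, 0 °C → rt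
Reagents that add atoms: chlorotrimethylsilane, C[Si](C)(C)Cl
Why: Standard alcohol silylation with the smallest silyl chloride, which reaches even the tertiary hydroxyl, removes the only acidic proton of the fragment and turns the carbinol oxygen into a fluoride-releasable alkoxide for step 9.

Step 6
Reactants: 7 2,5-dimethoxyphenol
Product: 8 2,5-dimethoxyphenyl N-isopropylcarbamate
Conditions: i-PrNCO, Et3N (cat.), CH2Cl2, rt
Reagents that add atoms: isopropyl isocyanate, CC(C)N=C=O
Why: Base-catalysed addition of the phenol to the isocyanate (carbamoylation) installs a strong ortho-directing group that can later be removed under mild E1cB conditions.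

Step 7
Reactants: 8 2,5-dimethoxyphenyl N-isopropylcarbamate
Product: 12 3,6-dimethoxy-2-(trimethylsilyl)phenyl N-isopropylcarbamate, via N-silyl carbamate 9 (not isolated), via aryllithium 10 (not isolated), via doubly silylated carbamate 11 (not isolated)
Conditions: TBSOTf, TMEDA, Et2O, 0 °C → rt; n-BuLi, TMEDA, −78 °C; Me3SiCl, −78 °C → rt; aq. NaHSO4
Reagents that add atoms: chlorotrimethylsilane, C[Si](C)(C)Cl
Why: Directed ortho-metalation (Snieckus type) after transient N-silylation of the carbamate N–H: the only ring position flanked by both the carbamate and a methoxy group is lithiated by cooperative direction, Me3SiCl traps the carbanion, and the labile N-silyl group falls off on acidic work-up.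

Step 8
Reactants: 12 3,6-dimethoxy-2-(trimethylsilyl)phenyl N-isopropylcarbamate
Product: 14 3,6-dimethoxy-2-(trimethylsilyl)phenyl trifluoromethanesulfonate, via silylphenol 13 (not isolated)
Conditions: DBU, Et2NH, MeCN, 40 °C; then PhNTf2, rt
Reagents that add atoms: N-phenylbis(trifluoromethanesulfonimide), O=S(=O)(N(c1ccccc1)S(=O)(=O)C(F)(F)F)C(F)(F)F
Why: E1cB cleavage of the secondary carbamate (DBU removes N–H, isopropyl isocyanate leaves and is trapped by Et2NH) followed by O-triflation of the phenoxide in the same flask, which avoids handling the protodesilylation-prone electron-rich silylphenol.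

Step 9
Reactants: 6 ethyl (S)-3,7-dimethyl-3-(trimethylsilyloxy)oct-6-enoate; 14 3,6-dimethoxy-2-(trimethylsilyl)phenyl trifluoromethanesulfonate
Product: 18 (S)-5,8-dimethoxy-2-methyl-2-(4-methylpent-3-en-1-yl)chroman-4-one, via 3,6-dimethoxybenzyne 15 (not isolated), via caesium alkoxide 16 (not isolated), via ortho aryl anion 17 (not isolated)
Conditions: 6 (1 equiv), 14 (2 equiv), CsF, 18-crown-6, THF, 0 °C → rt
Reagents that add atoms: none
Why: Proposed new method: fluoride strips the trimethylsilyl groups from both partners, so 14 collapses to the symmetric aryne 15 while 6 releases the tertiary alkoxide 16 in a flask that holds no O–H or N–H proton; 16 adds to either aryne carbon (C8a–O1), and the ortho aryl anion 17, inductively stabilised by the neighbouring methoxy group and six atoms from the ester carbonyl, closes ring B by 6-exo-trig acyl substitution (C4a–C4) with loss of ethoxide, which silicon takes up as Me3SiOEt and which thereby unmasks the next alkoxide instead of consuming aryne. The closest known reaction types are the aryne annulation of salicylate esters to xanthones (phenoxide addition, then acylation of the aryl anion), the acyl-alkylation of arynes with β-keto esters and the addition of potassium tert-butoxide to benzyne; what is new is an aliphatic tertiary alkoxide that carries an enolisable ester. No stereocentre is made: the carbinol C–O bond is never broken, so the (S) configuration from step 1 is carried into C2 as long as the alkoxide does not revert. Regioselectivity is not required, because both reactive carbons of 15 are equivalent and either mode of addition gives 18. The selectivity that is required is kinetic: capture of 16 by the aryne and ring closure of 17 must outrun retro-aldol cleavage of 16, 1,5-proton transfer from the C3 methylene to the aryl anion (which would end in β-elimination of the aryloxide) and external protonation; the proximity of the ester, the silyl mask, the non-acidic solvent, the excess of 14 for a high aryne flux and the low temperature are chosen to secure this.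

Step 10
Reactants: 18 (S)-5,8-dimethoxy-2-methyl-2-(4-methylpent-3-en-1-yl)chroman-4-one
Product: 19 (2S)-2-[2-(3,3-dimethyloxiran-2-yl)ethyl]-5,8-dimethoxy-2-methylchroman-4-one (both epoxide epimers)
Conditions: mCPBA, CH2Cl2, 0 °C
Reagents that add atoms: 3-chloroperbenzoic acid, OOC(=O)c1cccc(Cl)c1
Why: Prilezhaev epoxidation carried out while the trisubstituted alkene is the only C=C in the molecule, so no chromene alkene competes and Baeyer–Villiger attack on the aryl ketone is far slower; the new centre forms without control and is erased in step 15.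

Step 11
Reactants: 19 (2S)-2-[2-(3,3-dimethyloxiran-2-yl)ethyl]-5,8-dimethoxy-2-methylchroman-4-one
Product: 20 (2S)-6-bromo-2-[2-(3,3-dimethyloxiran-2-yl)ethyl]-5,8-dimethoxy-2-methylchroman-4-one
Conditions: NBS, MeCN, 0 °C → rt, dark
Reagents that add atoms: N-bromosuccinimide, O=C1CCC(=O)N1Br
Why: Electrophilic aromatic bromination: C6 is ortho to the C5 methoxy group, para to O1 and meta to the C4 carbonyl, whereas attack at C7 would place charge on the acyl-bearing C4a and is helped by one donor only, and no alkene is present at this stage to compete for the bromine.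

Step 12
Reactants: 20 (2S)-6-bromo-2-[2-(3,3-dimethyloxiran-2-yl)ethyl]-5,8-dimethoxy-2-methylchroman-4-one
Product: 21 (2S)-6-bromo-2-[2-(3,3-dimethyloxiran-2-yl)ethyl]-5,8-dimethoxy-2-methylchroman-4-ol (both C4 epimers)
Conditions: NaBH4, MeOH/THF, 0 °C → rt
Reagents that add atoms: none
Why: Borohydride 1,2-reduction of the aryl ketone, to which epoxide and aryl bromide are inert; both C4 epimers are used because the centre disappears in the next step.

Step 13
Reactants: 21 (2S)-6-bromo-2-[2-(3,3-dimethyloxiran-2-yl)ethyl]-5,8-dimethoxy-2-methylchroman-4-ol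
Product: 23 (2S)-6-bromo-2-[2-(3,3-dimethyloxiran-2-yl)ethyl]-5,8-dimethoxy-2-methyl-2H-chromene, via C4 mesylate 22 (not isolated)
Conditions: MsCl, Et3N (excess), CH2Cl2, 0 °C → rt
Reagents that add atoms: none
Why: Mesylation and elimination: the C4 hydroxyl is the only one in the molecule at this point, its mesylate is benzylic to a ring with oxygen donors at both ortho positions (C5 and C8a) and loses a C3 proton to the amine, and the basic medium spares the epoxide that acid-catalysed dehydration would destroy.

Step 14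
Reactants: 23 (2S)-6-bromo-2-[2-(3,3-dimethyloxiran-2-yl)ethyl]-5,8-dimethoxy-2-methyl-2H-chromene
Product: 24 5-[(2S)-6-bromo-5,8-dimethoxy-2-methyl-2H-chromen-2-yl]-2-methyl-3-(phenylselanyl)pentan-2-ol
Conditions: (PhSe)2, NaBH4, EtOH, rt; then 23, 50 °C
Reagents that add atoms: diphenyl diselenide, c1ccc(cc1)[Se][Se]c1ccccc1
Why: First stage of the Sharpless–Lauer epoxide-to-allylic-alcohol transposition: the soft selenolate opens the epoxide by SN2 at its less substituted carbon and leaves the oxygen on the dimethyl carbon, while aryl bromide and chromene alkene are inert.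

Step 15
Reactants: 24 5-[(2S)-6-bromo-5,8-dimethoxy-2-methyl-2H-chromen-2-yl]-2-methyl-3-(phenylselanyl)pentan-2-ol
Product: 26 (3E)-5-[(2S)-6-bromo-5,8-dimethoxy-2-methyl-2H-chromen-2-yl]-2-methylpent-3-en-2-ol, via selenoxide 25 (not isolated)
Conditions: 30% aq. H2O2, pyridine, THF, 0 °C → rt
Reagents that add atoms: none
Why: Selenoxide syn-elimination: the carbinol carbon carries no hydrogen, so the only β-hydrogens lie on the CH2 toward the ring and the alkene can form in one direction only, with the less crowded syn-periplanar transition state giving the (E) geometry.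

Step 16
Reactants: 26 (3E)-5-[(2S)-6-bromo-5,8-dimethoxy-2-methyl-2H-chromen-2-yl]-2-methylpent-3-en-2-ol; 27 (E)-cinnamaldehyde
Product: 29 (2E)-1-{(2S)-2-[(2E)-4-hydroxy-4-methylpent-2-en-1-yl]-5,8-dimethoxy-2-methyl-2H-chromen-6-yl}-3-phenylprop-2-en-1-ol (both carbinol epimers), via dilithio species 28 (not isolated)
Conditions: n-BuLi (2.1 equiv), THF, −78 °C; 27, −78 °C; H2O quench
Reagents that add atoms: none
Why: Bromine–lithium exchange and carbonyl addition: the first equivalent of base takes the hydroxyl proton, the second exchanges C6–Br faster than anything else can react at −78 °C, and the hard aryllithium adds 1,2 to the enal, the new carbinol centre being removed in step 17.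

Step 17
Reactants: 29 (2E)-1-{(2S)-2-[(2E)-4-hydroxy-4-methylpent-2-en-1-yl]-5,8-dimethoxy-2-methyl-2H-chromen-6-yl}-3-phenylprop-2-en-1-ol
Product: 30 (2E)-1-{(2S)-2-[(2E)-4-hydroxy-4-methylpent-2-en-1-yl]-5,8-dimethoxy-2-methyl-2H-chromen-6-yl}-3-phenylprop-2-en-1-one
Conditions: activated MnO2, CH2Cl2, rt, dark
Reagents that add atoms: none
Why: MnO2 oxidation of an allylic and benzylic secondary alcohol under neutral conditions, which suits the ionisation-prone carbinol and cannot touch the tertiary alcohol.

Step 18
Reactants: 30 (2E)-1-{(2S)-2-[(2E)-4-hydroxy-4-methylpent-2-en-1-yl]-5,8-dimethoxy-2-methyl-2H-chromen-6-yl}-3-phenylprop-2-en-1-one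
Product: 31 (2S)-2-[(2E)-4-hydroxy-4-methylpent-2-en-1-yl]-2-methyl-6-[(2E)-3-phenylprop-2-enoyl]-2H-chromene-5,8-dione
Conditions: (NH4)2Ce(NO3)6 (2.5 equiv), MeCN/H2O, −10 → 0 °C, short contact, dark; crude product used at once
Reagents that add atoms: water, O
Why: Oxidative demethylation of a 1,4-dimethoxyarene by tetravalent cerium: two one-electron oxidations with attack of water at C5 and C8 expel both methoxy groups as methanol and leave O1 as a vinylogous ester, and low temperature, short contact and darkness protect the tertiary allylic alcohol and the C2 centre.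

Step 19
Reactants: 31 (2S)-2-[(2E)-4-hydroxy-4-methylpent-2-en-1-yl]-2-methyl-6-[(2E)-3-phenylprop-2-enoyl]-2H-chromene-5,8-dione
Product: 32 (2E)-1-{(2S)-5,8-dihydroxy-2-[(2E)-4-hydroxy-4-methylpent-2-en-1-yl]-2-methyl-2H-chromen-6-yl}-3-phenylprop-2-en-1-one (CNP0327890.1)
Conditions: Na2S2O4, EtOAc/H2O, rt, argon, dark
Reagents that add atoms: none
Why: Dithionite reduction of a quinone to the hydroquinone, a fast two-electron reduction in a near-neutral two-phase system that should leave the enone unreduced, avoids base- or acid-promoted chalcone-to-flavanone cyclisation and does not touch C2.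

**Compound list**
1 | geraniol | CC(C)=CCC/C(C)=C/CO | starting material
2 | (2S,3S)-2,3-epoxygeraniol | CC(C)=CCC[C@]1(C)O[C@H]1CO | intermediate
3 | (S)-3,7-dimethyloct-6-ene-1,3-diol | OCC[C@@](C)(O)CCC=C(C)C | intermediate
4 | (S)-3-hydroxy-3,7-dimethyloct-6-enoic acid | OC(=O)C[C@@](C)(O)CCC=C(C)C | intermediate
5 | ethyl (S)-3-hydroxy-3,7-dimethyloct-6-enoate | CCOC(=O)C[C@@](C)(O)CCC=C(C)C | intermediate
6 | ethyl (S)-3,7-dimethyl-3-(trimethylsilyloxy)oct-6-enoate | CCOC(=O)C[C@@](C)(O[Si](C)(C)C)CCC=C(C)C | intermediate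
7 | 2,5-dimethoxyphenol | COc1ccc(OC)c(O)c1 | starting material
8 | 2,5-dimethoxyphenyl N-isopropylcarbamate | COc1ccc(OC)c(OC(=O)NC(C)C)c1 | intermediate
9 | 2,5-dimethoxyphenyl N-(tert-butyldimethylsilyl)-N-isopropylcarbamate (not isolated) | COc1ccc(OC)c(OC(=O)N(C(C)C)[Si](C)(C)C(C)(C)C)c1 | intermediate
10 | 2-lithio-3,6-dimethoxyphenyl N-(tert-butyldimethylsilyl)-N-isopropylcarbamate (not isolated) | COc1ccc(OC)c(OC(=O)N(C(C)C)[Si](C)(C)C(C)(C)C)c1[Li] | intermediate
11 | 3,6-dimethoxy-2-(trimethylsilyl)phenyl N-(tert-butyldimethylsilyl)-N-isopropylcarbamate (not isolated) | COc1ccc(OC)c(OC(=O)N(C(C)C)[Si](C)(C)C(C)(C)C)c1[Si](C)(C)C | intermediate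
12 | 3,6-dimethoxy-2-(trimethylsilyl)phenyl N-isopropylcarbamate | COc1ccc(OC)c(OC(=O)NC(C)C)c1[Si](C)(C)C | intermediate
13 | 3,6-dimethoxy-2-(trimethylsilyl)phenol (not isolated) | COc1ccc(OC)c(O)c1[Si](C)(C)C | intermediate
14 | 3,6-dimethoxy-2-(trimethylsilyl)phenyl trifluoromethanesulfonate | COc1ccc(OC)c(OS(=O)(=O)C(F)(F)F)c1[Si](C)(C)C | intermediate
15 | 3,6-dimethoxybenzyne (not isolated) | COC1=CC=C(OC)C#C1 | intermediate
16 | caesium (S)-1-ethoxy-3,7-dimethyl-1-oxooct-6-en-3-olate (not isolated) | CCOC(=O)C[C@@](C)([O-])CCC=C(C)C.[Cs+] | intermediate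
17 | caesium salt of the ortho aryl anion of ethyl (S)-3-(2,5-dimethoxyphenoxy)-3,7-dimethyloct-6-enoate (not isolated) | CCOC(=O)C[C@@](C)(Oc1[c-]c(OC)ccc1OC)CCC=C(C)C.[Cs+] | intermediate
18 | (S)-5,8-dimethoxy-2-methyl-2-(4-methylpent-3-en-1-yl)chroman-4-one | CC(C)=CCC[C@@]1(C)CC(=O)c2c(OC)ccc(OC)c2O1 | intermediate
19 | (2S)-2-[2-(3,3-dimethyloxiran-2-yl)ethyl]-5,8-dimethoxy-2-methylchroman-4-one | CC1(C)OC1CC[C@@]1(C)CC(=O)c2c(OC)ccc(OC)c2O1 | intermediate
20 | (2S)-6-bromo-2-[2-(3,3-dimethyloxiran-2-yl)ethyl]-5,8-dimethoxy-2-methylchroman-4-one | CC1(C)OC1CC[C@@]1(C)CC(=O)c2c(OC)c(Br)cc(OC)c2O1 | intermediate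
21 | (2S)-6-bromo-2-[2-(3,3-dimethyloxiran-2-yl)ethyl]-5,8-dimethoxy-2-methylchroman-4-ol | CC1(C)OC1CC[C@@]1(C)CC(O)c2c(OC)c(Br)cc(OC)c2O1 | intermediate
22 | C4 methanesulfonate of 21 (not isolated) | CC1(C)OC1CC[C@@]1(C)CC(OS(C)(=O)=O)c2c(OC)c(Br)cc(OC)c2O1 | intermediate
23 | (2S)-6-bromo-2-[2-(3,3-dimethyloxiran-2-yl)ethyl]-5,8-dimethoxy-2-methyl-2H-chromene | CC1(C)OC1CC[C@@]1(C)C=Cc2c(OC)c(Br)cc(OC)c2O1 | intermediate
24 | 5-[(2S)-6-bromo-5,8-dimethoxy-2-methyl-2H-chromen-2-yl]-2-methyl-3-(phenylselanyl)pentan-2-ol | CC(C)(O)C([Se]c1ccccc1)CC[C@@]1(C)C=Cc2c(OC)c(Br)cc(OC)c2O1 | intermediate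
25 | selenoxide of 24 (not isolated) | CC(C)(O)C([Se](=O)c1ccccc1)CC[C@@]1(C)C=Cc2c(OC)c(Br)cc(OC)c2O1 | intermediate
26 | (3E)-5-[(2S)-6-bromo-5,8-dimethoxy-2-methyl-2H-chromen-2-yl]-2-methylpent-3-en-2-ol | CC(C)(O)/C=C/C[C@@]1(C)C=Cc2c(OC)c(Br)cc(OC)c2O1 | intermediate
27 | (E)-cinnamaldehyde | O=C/C=C/c1ccccc1 | starting material
28 | C6-lithio lithium alkoxide derived from 26 (not isolated) | [Li]OC(C)(C)/C=C/C[C@@]1(C)C=Cc2c(OC)c([Li])cc(OC)c2O1 | intermediate
29 | (2E)-1-{(2S)-2-[(2E)-4-hydroxy-4-methylpent-2-en-1-yl]-5,8-dimethoxy-2-methyl-2H-chromen-6-yl}-3-phenylprop-2-en-1-ol | CC(C)(O)/C=C/C[C@@]1(C)C=Cc2c(OC)c(C(O)/C=C/c3ccccc3)cc(OC)c2O1 | intermediate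
30 | (2E)-1-{(2S)-2-[(2E)-4-hydroxy-4-methylpent-2-en-1-yl]-5,8-dimethoxy-2-methyl-2H-chromen-6-yl}-3-phenylprop-2-en-1-one | CC(C)(O)/C=C/C[C@@]1(C)C=Cc2c(OC)c(C(=O)/C=C/c3ccccc3)cc(OC)c2O1 | intermediate
31 | (2S)-2-[(2E)-4-hydroxy-4-methylpent-2-en-1-yl]-2-methyl-6-[(2E)-3-phenylprop-2-enoyl]-2H-chromene-5,8-dione | CC(C)(O)/C=C/C[C@@]1(C)C=CC2=C(O1)C(=O)C=C(C(=O)/C=C/c3ccccc3)C2=O | intermediate
32 | (2E)-1-{(2S)-5,8-dihydroxy-2-[(2E)-4-hydroxy-4-methylpent-2-en-1-yl]-2-methyl-2H-chromen-6-yl}-3-phenylprop-2-en-1-one | CC(C)(O)/C=C/C[C@@]1(C)C=Cc2c(O)c(C(=O)/C=C/c3ccccc3)cc(O)c2O1 | target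

**Step count**
- Total step count: 19
- Longest linear sequence: 16 (steps 1–5 and 9–19, from geraniol)

**Three steps most likely to fail**

1. Step 9 (aryne O-arylation and acylation).
What may go wrong:
- Retro-aldol fragmentation of the unmasked tertiary alkoxide, which would also erode the enantiomeric purity if it is reversible.
- Slow attack of a hindered alkoxide at an aryne carbon that stands next to a methoxy group.
- Proton transfer from the C3 methylene to the aryl anion, followed by β-elimination of the aryloxide.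
- Ene reaction of surplus aryne with the side-chain alkene.

The fallback sets out from diol 3 and comes back to the route at chromanone 18. It makes the two ring bonds one after the other by known reactions, C4a–C4 first by carbonyl addition and C8a–O1 last by palladium-catalysed etherification. Diol 3 is oxidised only to the aldehyde stage (TEMPO, PhI(OAc)2, CH2Cl2) to give (S)-3-hydroxy-3,7-dimethyloct-6-enal F1. Commercial 2-bromo-1,4-dimethoxybenzene is deprotonated between bromine and methoxy with LiN(iPr)2 in THF at −78 °C to give (2-bromo-3,6-dimethoxyphenyl)lithium F2. A little over two equivalents of F2 add to F1 at −78 °C to give (3S)-1-(2-bromo-3,6-dimethoxyphenyl)-3,7-dimethyloct-6-ene-1,3-diol F3 as both carbinol epimers. TBSCl and imidazole silylate only the secondary hydroxyl and give (3S)-1-(2-bromo-3,6-dimethoxyphenyl)-1-(tert-butyldimethylsilyloxy)-3,7-dimethyloct-6-en-3-ol F4. Intramolecular Buchwald-type C–O coupling follows (Pd(OAc)2, 2-(di-tert-butylphosphino)-1,1'-binaphthyl, Cs2CO3, toluene, 80 °C). The tertiary alkoxide offers no hydrogen for β-hydride elimination and its carbinol C–O bond stays intact, so the coupling gives (2S)-4-(tert-butyldimethylsilyloxy)-5,8-dimethoxy-2-methyl-2-(4-methylpent-3-en-1-yl)chromane F5. Bu4NF frees (2S)-5,8-dimethoxy-2-methyl-2-(4-methylpent-3-en-1-yl)chroman-4-ol F6, and Dess–Martin periodinane oxidises it to 18.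

2. Step 18 (cerium oxidation).
What may go wrong:
- Acid-promoted ionisation or allylic transposition of the free tertiary allylic alcohol in the strongly acidic medium.
- Over-oxidation at the chromene alkene.
- Addition of water to the very electrophilic acylquinone.
- Electrocyclic opening of ring B at the quinone stage, with erosion of the C2 configuration.

The fallback sets out from 26 and comes back at the target 32. It changes the protecting-group plan so that the oxidation never meets a free allylic alcohol and the last operation is a buffered desilylation. It does not remove the risk of ring opening at the quinone stage, which is still met only by cold, dark and short handling. TESOTf and 2,6-lutidine (CH2Cl2, −78 → 0 °C) give the triethylsilyl ether of 26 F7. One equivalent of n-BuLi at −78 °C gives the C6 aryllithium F8, which adds to 27 to give the silyl-protected carbinol F9. MnO2 gives the silyl-protected chalcone F10. (NH4)2Ce(NO3)6 in cold aqueous MeCN gives the silyl-protected quinone F11, and Na2S2O4 gives the silyl-protected hydroquinone F12. HF·pyridine buffered with excess pyridine (THF, 0 °C) then releases 32. Any silyl loss during the oxidation converges on the same product.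

3. Step 16 (exchange and addition).
What may go wrong:
- Incomplete bromine–lithium exchange within the lithium alkoxide aggregate.
- Premature protonation of the aryllithium.
- Conjugate instead of carbonyl addition.
- Ionisation of the doubly activated carbinol on work-up.

The fallback sets out from 26 and comes back at chalcone 30. It replaces the carbanion chemistry by cross-coupling and an aldol condensation. Stille coupling of 26 with tributyl(1-ethoxyvinyl)stannane (Pd(PPh3)4, CuI, CsF, DMF, 45 °C) gives the 6-(1-ethoxyvinyl)chromene F13. Brief treatment with dilute aqueous HCl in THF at 0 °C hydrolyses the enol ether to the 6-acetylchromene F14. Claisen–Schmidt condensation with benzaldehyde (KOH, EtOH, rt) gives the (E)-enone 30.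

**Further compounds**
F1 | step 9 | (S)-3-hydroxy-3,7-dimethyloct-6-enal | O=CC[C@@](C)(O)CCC=C(C)C
F2 | step 9 | (2-bromo-3,6-dimethoxyphenyl)lithium | COc1ccc(OC)c(Br)c1[Li]
F3 | step 9 | (3S)-1-(2-bromo-3,6-dimethoxyphenyl)-3,7-dimethyloct-6-ene-1,3-diol | OC(C[C@@](C)(O)CCC=C(C)C)c1c(Br)c(OC)ccc1OC
F4 | step 9 | (3S)-1-(2-bromo-3,6-dimethoxyphenyl)-1-(tert-butyldimethylsilyloxy)-3,7-dimethyloct-6-en-3-ol | CC(C)(C)[Si](C)(C)OC(C[C@@](C)(O)CCC=C(C)C)c1c(Br)c(OC)ccc1OC
F5 | step 9 | (2S)-4-(tert-butyldimethylsilyloxy)-5,8-dimethoxy-2-methyl-2-(4-methylpent-3-en-1-yl)chromane | CC(C)=CCC[C@@]1(C)CC(O[Si](C)(C)C(C)(C)C)c2c(OC)ccc(OC)c2O1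
F6 | step 9 | (2S)-5,8-dimethoxy-2-methyl-2-(4-methylpent-3-en-1-yl)chroman-4-ol | CC(C)=CCC[C@@]1(C)CC(O)c2c(OC)ccc(OC)c2O1
F7 | step 18 | triethylsilyl ether of 26 | CC[Si](CC)(CC)OC(C)(C)/C=C/C[C@@]1(C)C=Cc2c(OC)c(Br)cc(OC)c2O1
F8 | step 18 | C6 aryllithium from F7 | CC[Si](CC)(CC)OC(C)(C)/C=C/C[C@@]1(C)C=Cc2c(OC)c([Li])cc(OC)c2O1
F9 | step 18 | triethylsilyl ether of 29 | CC[Si](CC)(CC)OC(C)(C)/C=C/C[C@@]1(C)C=Cc2c(OC)c(C(O)/C=C/c3ccccc3)cc(OC)c2O1
F10 | step 18 | triethylsilyl ether of 30 | CC[Si](CC)(CC)OC(C)(C)/C=C/C[C@@]1(C)C=Cc2c(OC)c(C(=O)/C=C/c3ccccc3)cc(OC)c2O1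
F11 | step 18 | triethylsilyl ether of 31 | CC[Si](CC)(CC)OC(C)(C)/C=C/C[C@@]1(C)C=CC2=C(O1)C(=O)C=C(C(=O)/C=C/c3ccccc3)C2=O
F12 | step 18 | triethylsilyl ether of 32 | CC[Si](CC)(CC)OC(C)(C)/C=C/C[C@@]1(C)C=Cc2c(O)c(C(=O)/C=C/c3ccccc3)cc(O)c2O1
F13 | step 16 | (3E)-5-[(2S)-6-(1-ethoxyvinyl)-5,8-dimethoxy-2-methyl-2H-chromen-2-yl]-2-methylpent-3-en-2-ol | CC(C)(O)/C=C/C[C@@]1(C)C=Cc2c(OC)c(C(=C)OCC)cc(OC)c2O1
F14 | step 16 | 1-{(2S)-2-[(2E)-4-hydroxy-4-methylpent-2-en-1-yl]-5,8-dimethoxy-2-methyl-2H-chromen-6-yl}ethanone | CC(C)(O)/C=C/C[C@@]1(C)C=Cc2c(OC)c(C(C)=O)cc(OC)c2O1
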